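Time has taken the substrate of the north-east flask down to a reading of 0% at 192 h, and the question is what is left to win from that flask.

| setting | north-east | north-west | flask |
|---|---|---|---|
| substrate | 0.24 M | 0.24 M | 0.24 M |
| coupling partner | 0.60 M | 0.60 M | 0.600 M |
| initiator | 2.4 mM | 2.4 mM | 2.4 mM |
| radical scavenger | 0.24 mM | 0.24 mM | 0.24 mM |
| temperature | 25 °C | 20 °C | 25 °C |
| remark | the very flask that is asked about, followed so far | run made earlier |  |
| time |  |  | 8.0 d |

| run | time / h | target / % | substrate / % |
|---|---|---|---|
| north-east | 15.0 | 26 | 68 |
| north-east | 30.0 | 45 | 40 |
| north-east | 60.0 | 52 | 15 |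
| north-east | 96.0 | 50 | 6 |
| north-east | 192 | 49 | 0 |
| north-west | 15.0 | 8 | 89 |
| north-west | 30.0 | 32 | 64 |
| north-west | 60.0 | 50 | 35 |
| north-west | 96.0 | 50 | 19 |
| north-west | 192 | 43 | 3 |

(standard deviation of a reading: 1.5 percentage points)

- Friday's: at 8.0 d take out 90% of the by-product then present, then wait 15 d
- Saturday's: change nothing and wait 15 d more
- Wednesday's: at 8.0 d add coupling partner, 100% of the amount charged, then wait 15 d
- Thursday's: at 8.0 d raise the temperature by 10 K, then wait 15 d

- additions bring no volume worth counting
- the numbers in the tables scatter by 1.5 percentage points (one standard deviation)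

1. target, in percent of the substrate first charged, at 8.0 d
2. what to do for the largest gain in target; "none" if nothing gains more than 2 percentage points (Friday's / Saturday's / Wednesday's / Thursday's / none)
3. target present, in percent of the substrate first charged, after Saturday's
4. target present, in percent of the substrate first charged, after Thursday's

What stands in the north-east flask now? Its reading at 192 h, the asked time itself, is 49%, and it lies 1 percentage point under the reading at 96.0 h, which is less than the scatter of 1.5 points. So we say 49% now, and the same after Saturday's.

Why does target stop there? In the north-east flask at 192 h we reckon 1.04 for the end ratio ρ, the part of the charge that is neither substrate nor target, over the part that is target. The colder north-west flask started more slowly, with 89% of its substrate left at 15.0 h against 68% in the north-east flask, yet at 192 h its ρ reads 1.26, higher than the north-east value. A one-way loss slowed by the cold as the substrate was should not have run further in the north-west flask, so we take target to stand in a balance with the missing part (thermodynamic control), with ρ falling on warming. With the substrate of the north-east flask read at 0%, target there is 1/(1+ρ) of the charge, and we bet on Thursday's.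

How far does 10 K go? Two steps of the change from the north-west to the north-east flask give ρ = 0.715, so our estimate for target is 58.3%. The north-west ρ was still climbing, from 0.620 at 96.0 h, so its end value may stand higher still, and we hold our target estimate to be low.

The forecast gives 49.5% now, Thursday's as best, 49% after Saturday's and 61% after Thursday's, the last above our estimate: “That points to a reversible target ⇌ by-product equilibrium rather than a sink”.

The flask gives 49.9% now, Thursday's as best with a gain of 21 points, 50.0% after Saturday's and 71.4% after Thursday's.

    initiator → 2 initiating radical (k = 0.0100 h⁻¹, Ea = 101 kJ mol⁻¹)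
    substrate + initiating radical → capped initiator + first chain carrier (k = 47000 M⁻¹ s⁻¹, Ea = 10.0 kJ mol⁻¹)
    coupling partner + first chain carrier ⇌ target + second chain carrier (K = 1.20, k = 18000 M⁻¹ s⁻¹, Ea = 33.0 kJ mol⁻¹, ΔH = −32.0 kJ mol⁻¹)
    substrate + second chain carrier → by-product + first chain carrier (k = 4.50 × 10⁶ M⁻¹ h⁻¹, Ea = 43.0 kJ mol⁻¹)
    2 second chain carrier → ended chains A (k = 8.00 × 10⁷ M⁻¹ s⁻¹, Ea = 15.0 kJ mol⁻¹)
    target ⇌ isomer of the product (K = 1.00, k = 0.0260 h⁻¹, Ea = 107 kJ mol⁻¹, ΔH = −70.0 kJ mol⁻¹)
    second chain carrier + radical scavenger → ended chains B (k = 5.80 × 10⁷ M⁻¹ s⁻¹, Ea = 15.0 kJ mol⁻¹)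
    (constants at 25 °C)

Thursday's result stands 10 points above the forecast. The missing part in the flask at 192 h is the isomer of the product, 49.5% of the substrate charged, and the relaxation half-life of target and isomer of the product, by this step alone and both ways together, is 13.3 h, short against 8.0 d. After Thursday's, ρ is 0.400. Half that 10 K step again gives ρ = 0.248 and target 80.1%, and the same flask run at 40 °C ends with 79.3% of target.

(The runs are simulated for an exercise; noise was put on by code.)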